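The intermediate is a fork in this flask, so I follow one molecule of it.

    partner + intermediate → product (k1 = 64 /M/s)
    partner + leaving ligand ⇌ idle adduct, settled at all times (K2 = 12 /M)
    starting material ⇌ intermediate + leaving ligand (K3 = 2.6 × 10⁻⁶ M, k3 = 0.0011 /s)
    intermediate → decomposed reagent (k4 = 8.0 × 10⁻⁴ /s)
    scavenger + leaving ligand → scavenged by-product (k5 = 0.17 /M/s)
    solid reagent ⇌ partner, rate k6*(cs6 - [partner]) while solid is left; crystals form when [partner] > cs6 (cs6 = 47 mM, k6 = 0.0030 /s)

starting material 0.10 M; solid reagent 0.120 M; time 40 min

- for leaving ligand the idle adduct is counted in
- as a solid, counted per litre of solution: solid reagent
- the amount of scavenger is what is sought; it is there from the start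
- at the start none of the solid reagent is in solution
- run time (flask): 40 min

- the concentration of scavenger at which the part of the starting material that has reacted at 40 min is just 70 %, in M

Starting material breaks with 0.0011 /s, and its intermediate, taken in a steady state, either meets partner or takes the leaving ligand back with 423 /M/s. The asked part needs φ = 0.456: φ, the required chance, is the mean share of intermediate that must go on to product, the logarithm of charged over remaining starting material divided by k3 times the time.

The mean use of partner is 1.75 mM/min, and dissolving must supply it, so I put partner P at 37.3 mM. Decay of the intermediate is far slower than capture, so I drop it. Then φ asks for free ligand L of 6.73 mM. Scavenger S must remove ligand at the mean rate, which takes S = 0.0255 M. Counting ligand left free or in the idle adduct, the run uses 0.0603 M of scavenger. The solid should last, since product, dissolved partner and partner held in the idle adduct together take less than the charge.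

I reckon the charge in two ways, both with S falling evenly. The plain mean adds half of that use to S and gives 0.0556 M, but this charge is smaller than the use, so this way cheats. Ligand goes with the inverse of S, so the second way matches the mean inverse instead. Charge over final scavenger is then 10.6, and the charge is 0.0665 M. I commit to that.

The forecast says 0.054 M, holding that “about 45% of the intermediate formed can go on to product”. That chance is close to mine, but its charge is lower.

The simulation gives 0.0646 M, which is 0.646 of the starting material charged, and 10.6 % of that scavenger is still free at 40.0 min. The formula for φ, applied to each stretch of this flask, gives a mean chance of 0.454 up to 20.0 min and 0.458 from there to 40 min. In a second flask with a quarter more scavenger, 74.2 % has reacted at 40 min, so its mean chance is 0.513.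

The numbers of this flask are assumed.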